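**Plan**

1. Ring numbering used throughout: C1 = C=O, C2 = C(CH2OH), C3 = ring CH=, C4 = CH–O-angeloyl, C5 = CH–iPr, C6 = CH–O-acyl. The retrosynthesis first cuts the two ester C–O bonds (at C4 and C6), then cuts the ring bonds C3–C4 and C1–C2 together, which removes C2–C3 as a C-silylated propargyl ether.
2. What makes this possible: the O on C4, the iPr on C5 and the O on C6 are all cis and surround C1=O. Rejoining C1, C4, C5 and C6 gives a meso, all-cis 2,4-bis(benzyloxy)-3-isopropylcyclobutanone (mirror plane through C1=O and C5) whose two C(=O)–C(α) bonds are enantiotopic.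
3. Forward: squaric acid → dibenzyl squarate → hydride reduction, benzylation, isopropyl addition with 1,3-carbonyl transposition → cyclobutenone → hydrogenation → meso four-membered ketone. Nickel-catalysed insertion of the alkyne two-carbon unit then builds the six-membered ring, followed by debenzylation, two successive esterifications and fluoride.
4. Stereochemistry: the all-cis relative configuration comes from syn hydrogenation anti to the single C–OBn centre. The absolute configuration comes from the chiral ligand, which decides which enantiotopic ring bond nickel opens; the migrating carbon keeps its configuration. The (E)-enoate comes from a stabilized Wittig reaction, the (Z)-enoate from angelic acid.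
5. Helper group: the benzyldimethylsilyl group on the alkyne steers the insertion regiochemistry, then screens C4–OH so that C6–OH is esterified first, and leaves with fluoride in the last step.

Key step: step 7

Assumption: which antipode of the phosphoramidite ligand opens the required enantiotopic bond cannot be derived from precedent; the one that furnishes 10 would be identified from the first run.

**Route**

Step 1
Reactants: 1 squaric acid (3,4-dihydroxycyclobut-3-ene-1,2-dione)
Product: 2 dibenzyl squarate (3,4-bis(benzyloxy)cyclobut-3-ene-1,2-dione)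
Conditions: BnOH (6 equiv), toluene, reflux, Dean–Stark
Reagents that add atoms: benzyl alcohol, OCc1ccccc1
Why: Azeotropic Fischer-type esterification of the strongly acidic vinylogous diacid, which catalyses its own esterification; no stereocentre is involved.

Step 2
Reactants: 2 dibenzyl squarate
Product: 3 rac-2,3-bis(benzyloxy)-4-hydroxycyclobut-2-en-1-one
Conditions: LiAlH(OtBu)3 (1.1 equiv), THF, −78 °C; aq. NH4Cl
Reagents that add atoms: none
Why: Chemoselective 1,2-hydride reduction of one squarate carbonyl should stop at the mono-alcohol because the remaining carbonyl is a deactivated vinylogous ester; the new centre is racemic, which is harmless because both enantiomers converge on the meso ketone later.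

Step 3
Reactants: 3 rac-2,3-bis(benzyloxy)-4-hydroxycyclobut-2-en-1-one
Product: 4 rac-2,3,4-tris(benzyloxy)cyclobut-2-en-1-one
Conditions: BnBr (3 equiv), Ag2O (2 equiv), 4 Å molecular sieves, CH2Cl2, rt, dark
Reagents that add atoms: benzyl bromide, BrCc1ccccc1
Why: Ag2O-promoted Williamson etherification is neither acidic nor strongly basic, so the acid-labile 4-hydroxycyclobutenone should be benzylated without ionization or ring opening.

Step 4
Reactants: 4 rac-2,3,4-tris(benzyloxy)cyclobut-2-en-1-one
Product: 6 rac-2,4-bis(benzyloxy)-3-(propan-2-yl)cyclobut-2-en-1-one, via tertiary cyclobutenol 5 (not isolated)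
Conditions: i-PrMgCl (1.3 equiv), CeCl3 (1.3 equiv), THF, −78 °C; then 1 M HCl, THF, 0 °C
Reagents that add atoms: isopropylmagnesium chloride, CC(C)[Mg]Cl; water, O
Why: Organocerium 1,2-addition to the vinylogous ester carbonyl, then acid-induced ionization of the only free (tertiary, allylic) alcohol, water capture at the benzyloxy-bearing terminus and loss of benzyl alcohol (Stork–Danheiser-type 1,3-carbonyl transposition) should place the ketone opposite the isopropyl-bearing carbon.

Step 5
Reactants: 6 rac-2,4-bis(benzyloxy)-3-(propan-2-yl)cyclobut-2-en-1-one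
Product: 7 (2R,3r,4S)-2,4-bis(benzyloxy)-3-(propan-2-yl)cyclobutan-1-one (meso; both benzyloxy groups and the isopropyl group on one face)
Conditions: H2 (3 atm), 10% Pd/C, pyridine (0.5 equiv), EtOAc, rt
Reagents that add atoms: none
Why: Heterogeneous syn hydrogenation of the strained ring alkene should occur on the face anti to the existing C4–OBn group, so both new hydrogens land there and the C2–OBn and C3–iPr groups end up cis to C4–OBn (all-cis, meso from either enantiomer of 6); pyridine-moderated Pd/C is the known way to spare benzyl ethers.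

Step 6
Reactants: 8 tert-butyldimethyl(prop-2-yn-1-yloxy)silane
Product: 9 benzyl[3-(tert-butyldimethylsilyloxy)prop-1-yn-1-yl]dimethylsilane
Conditions: n-BuLi (1.05 equiv), THF, −78 °C; then BnMe2SiCl, −78 °C → rt
Reagents that add atoms: benzylchlorodimethylsilane, C[Si](C)(Cl)Cc1ccccc1
Why: C-silylation of the lithium acetylide of a terminal alkyne is routine and installs the fluoride-removable silyl group that the key step needs.

Step 7
Reactants: 7 meso all-cis 2,4-bis(benzyloxy)-3-(propan-2-yl)cyclobutan-1-one; 9 benzyl[3-(tert-butyldimethylsilyloxy)prop-1-yn-1-yl]dimethylsilane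
Product: 10 (4R,5R,6S)-4,6-bis(benzyloxy)-3-[benzyl(dimethyl)silyl]-2-[(tert-butyldimethylsilyloxy)methyl]-5-(propan-2-yl)cyclohex-2-en-1-one (C4, C5, C6 substituents all cis)
Conditions: Ni(cod)2 (10 mol %), L* = 1,1'-binaphthyl-2,2'-diyl N,N-bis(1-phenylethyl)phosphoramidite (20 mol %; axis and both stereocentres of like configuration, enantiomer giving 10 as drawn), 9 (1.5 equiv), toluene, 60 °C
Reagents that add atoms: none
Why: Proposed new method: zerovalent nickel joins the C=O of 7 and alkyne 9 by oxidative cyclization on the carbonyl face that carries only hydrogens, giving a spiro oxanickelacyclopentene; β-carbon elimination then opens one C(=O)–C(α) bond to a seven-membered nickelacycle, and C(sp3)–C(sp2) reductive elimination releases the cyclohexenone. The closest known reaction types are the Ni(cod)2/phosphine-catalysed intermolecular insertion of internal alkynes into cyclobutanones, 3-azetidinones and 3-oxetanones and the nickel/chiral phosphoramidite enantioselective intramolecular alkene insertion into prochiral cyclobutanones; new here is the enantiotopic-bond-selective intermolecular case on a meso 2,4-dialkoxy ketone, where the α-oxygen substituents should ease β-carbon elimination as the ring heteroatoms do in the azetidinone and oxetanone cases. The six-membered ring is closed not by an endo or exo cyclization but by two-carbon ring expansion of the four-membered ring (formal [4+2]), the ring-closing event being reductive elimination from the seven-membered nickelacycle. No stereocentre is created: C4, C5 and C6 keep the all-cis relationship of 7 because the migrating carbon retains its configuration through β-carbon elimination and reductive elimination, and the absolute configuration is fixed by the ligand, which must direct cleavage of the C1–C2 bond of 7, that is the bond to the (R)-configured α-carbon. Regioselectivity comes from silicon, which takes the position α to nickel in the oxidative cyclization (as in nickel-mediated couplings of silylalkynes with carbonyl compounds), so the CH2OTBS-bearing carbon bonds to the carbonyl carbon and the silyl-bearing carbon to the migrating carbon. Chemoselectivity (no alkyne oligomerization, no β-hydride elimination from the alkylnickel, no epimerization of the α-alkoxy centres) should be secured by the hindered, slowly oligomerizing silylalkyne, the neutral medium and the moderate temperature.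

Step 8
Reactants: 10 bis(benzyl ether) silyl enone
Product: 11 (4R,5R,6S)-3-[benzyl(dimethyl)silyl]-2-[(tert-butyldimethylsilyloxy)methyl]-4,6-dihydroxy-5-(propan-2-yl)cyclohex-2-en-1-one
Conditions: BCl3 (6 equiv), C6HMe5 (8 equiv), CH2Cl2, −78 °C; MeOH quench
Reagents that add atoms: none
Why: Lewis-acid debenzylation with pentamethylbenzene as benzyl-cation scavenger should cleave both benzyl ethers at low temperature while the enone, the alkenylsilane and the primary silyl ether survive; no stereocentre is touched.

Step 9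
Reactants: 12 (tert-butyldimethylsilyloxy)acetaldehyde; 13 ethyl 2-(triphenylphosphoranylidene)propanoate
Product: 14 ethyl (E)-4-(tert-butyldimethylsilyloxy)-2-methylbut-2-enoate
Conditions: CH2Cl2, rt
Reagents that add atoms: none
Why: Wittig olefination with a stabilized α-methyl ylide should give the (E)-trisubstituted enoate as the strongly favoured isomer.

Step 10
Reactants: 14 ethyl (E)-4-(tert-butyldimethylsilyloxy)-2-methylbut-2-enoate
Product: 15 (E)-4-(tert-butyldimethylsilyloxy)-2-methylbut-2-enoic acid
Conditions: LiOH·H2O (3 equiv), THF/MeOH/H2O, 0 °C → rt; then cold 1 M HCl to pH 4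
Reagents that add atoms: lithium hydroxide, [Li+].[OH-]
Why: Saponification of the ethyl ester under conditions a primary silyl ether tolerates; the alkene geometry is not affected.

Step 11
Reactants: 11 silyl enone diol; 15 (E)-4-(tert-butyldimethylsilyloxy)-2-methylbut-2-enoic acid
Product: 17 (4R,5S,6S)-3-[benzyl(dimethyl)silyl]-2-[(tert-butyldimethylsilyloxy)methyl]-6-[(E)-4-(tert-butyldimethylsilyloxy)-2-methylbut-2-enoyloxy]-4-hydroxy-5-(propan-2-yl)cyclohex-2-en-1-one, via mixed anhydride 16 (not isolated)
Conditions: 15 (1.1 equiv), 2,4,6-Cl3C6H2COCl (1.1 equiv), Et3N (1.5 equiv), toluene, rt; then 11, DMAP (1.2 equiv), −20 → 0 °C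
Reagents that add atoms: none
Why: Yamaguchi esterification should acylate the C6 hydroxyl selectively because the C4 hydroxyl is flanked by the C3 benzyldimethylsilyl group and the cis isopropyl group; the C6 centre is not epimerized under these mild conditions.

Step 12
Reactants: 17 C6 mono-ester with free C4 hydroxyl; 18 angelic acid ((Z)-2-methylbut-2-enoic acid)
Product: 20 (4R,5R,6S)-3-[benzyl(dimethyl)silyl]-2-[(tert-butyldimethylsilyloxy)methyl]-6-[(E)-4-(tert-butyldimethylsilyloxy)-2-methylbut-2-enoyloxy]-4-[(Z)-2-methylbut-2-enoyloxy]-5-(propan-2-yl)cyclohex-2-en-1-one, via angelic mixed anhydride 19 (not isolated)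
Conditions: 18 (4 equiv), 2,4,6-Cl3C6H2COCl (4 equiv), Et3N (4 equiv), toluene, rt; then 17, 75 °C
Reagents that add atoms: none
Why: Yamaguchi-type mixed-anhydride acylation without a nucleophilic catalyst is the established way to make angelates of hindered secondary alcohols without Z-to-E isomerization; the carbinol configuration is retained.

Step 13
Reactants: 20 fully protected diester
Product: 23 (4S,5S,6S)-6-[(E)-4-hydroxy-2-methylbut-2-enoyloxy]-2-(hydroxymethyl)-4-[(Z)-2-methylbut-2-enoyloxy]-5-(propan-2-yl)cyclohex-2-en-1-one (CNP0281432.2), via O-desilylated alkenylsilane 21 (not isolated), via fluorosilane 22 (not isolated)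
Conditions: TBAF (4 equiv), THF, 0 °C → rt; pH 7 buffer
Reagents that add atoms: none
Why: Fluoride should cleave both tert-butyldimethylsilyl ethers and, by the established fluoride protodesilylation of benzyldimethylsilyl alkenes (loss of the benzyl group as toluene, then ipso-protonation of the fluorosilane, here helped by the neighbouring CH2OH), replace the C3 silyl group by hydrogen without touching any stereocentre or double bond.

**Compound list**

1 | squaric acid (3,4-dihydroxycyclobut-3-ene-1,2-dione) | O=C1C(O)=C(O)C1=O | starting material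
2 | dibenzyl squarate (3,4-bis(benzyloxy)cyclobut-3-ene-1,2-dione) | O=C1C(OCc2ccccc2)=C(OCc2ccccc2)C1=O | intermediate
3 | rac-2,3-bis(benzyloxy)-4-hydroxycyclobut-2-en-1-one | O=C1C(OCc2ccccc2)=C(OCc2ccccc2)C1O | intermediate
4 | rac-2,3,4-tris(benzyloxy)cyclobut-2-en-1-one | O=C1C(OCc2ccccc2)=C(OCc2ccccc2)C1OCc3ccccc3 | intermediate
5 | 2,3,4-tris(benzyloxy)-1-(propan-2-yl)cyclobut-2-en-1-ol (racemic, diastereomer mixture) | OC1(C(C)C)C(OCc2ccccc2)=C(OCc2ccccc2)C1OCc3ccccc3 | intermediate (not isolated)
6 | rac-2,4-bis(benzyloxy)-3-(propan-2-yl)cyclobut-2-en-1-one | O=C1C(OCc2ccccc2)=C(C(C)C)C1OCc3ccccc3 | intermediate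
7 | (2R,3r,4S)-2,4-bis(benzyloxy)-3-(propan-2-yl)cyclobutan-1-one (meso, all-cis) | O=C1[C@@H](OCc2ccccc2)[C@@H](C(C)C)[C@H]1OCc3ccccc3 | intermediate
8 | tert-butyldimethyl(prop-2-yn-1-yloxy)silane | C#CCO[Si](C)(C)C(C)(C)C | starting material
9 | benzyl[3-(tert-butyldimethylsilyloxy)prop-1-yn-1-yl]dimethylsilane | C[Si](C)(Cc1ccccc1)C#CCO[Si](C)(C)C(C)(C)C | intermediate
10 | (4R,5R,6S)-4,6-bis(benzyloxy)-3-[benzyl(dimethyl)silyl]-2-[(tert-butyldimethylsilyloxy)methyl]-5-(propan-2-yl)cyclohex-2-en-1-one | C(c2ccccc2)O[C@H]1C([Si](C)(C)Cc2ccccc2)=C(CO[Si](C)(C)C(C)(C)C)C(=O)[C@@H](OCc2ccccc2)[C@H]1C(C)C | intermediate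
11 | (4R,5R,6S)-3-[benzyl(dimethyl)silyl]-2-[(tert-butyldimethylsilyloxy)methyl]-4,6-dihydroxy-5-(propan-2-yl)cyclohex-2-en-1-one | O[C@H]1C([Si](C)(C)Cc2ccccc2)=C(CO[Si](C)(C)C(C)(C)C)C(=O)[C@@H](O)[C@H]1C(C)C | intermediate
12 | (tert-butyldimethylsilyloxy)acetaldehyde | O=CCO[Si](C)(C)C(C)(C)C | starting material
13 | ethyl 2-(triphenylphosphoranylidene)propanoate | CCOC(=O)C(C)=P(c1ccccc1)(c1ccccc1)c1ccccc1 | starting material
14 | ethyl (E)-4-(tert-butyldimethylsilyloxy)-2-methylbut-2-enoate | CCOC(=O)/C(C)=C/CO[Si](C)(C)C(C)(C)C | intermediate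
15 | (E)-4-(tert-butyldimethylsilyloxy)-2-methylbut-2-enoic acid | OC(=O)/C(C)=C/CO[Si](C)(C)C(C)(C)C | intermediate
16 | (E)-4-(tert-butyldimethylsilyloxy)-2-methylbut-2-enoic 2,4,6-trichlorobenzoic anhydride | CC(C)(C)[Si](C)(C)OC/C=C(\C)C(=O)OC(=O)c1c(Cl)cc(Cl)cc1Cl | intermediate (not isolated)
17 | (4R,5S,6S)-3-[benzyl(dimethyl)silyl]-2-[(tert-butyldimethylsilyloxy)methyl]-6-[(E)-4-(tert-butyldimethylsilyloxy)-2-methylbut-2-enoyloxy]-4-hydroxy-5-(propan-2-yl)cyclohex-2-en-1-one | O[C@H]1C([Si](C)(C)Cc2ccccc2)=C(CO[Si](C)(C)C(C)(C)C)C(=O)[C@@H](OC(=O)/C(C)=C/CO[Si](C)(C)C(C)(C)C)[C@H]1C(C)C | intermediate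
18 | angelic acid ((Z)-2-methylbut-2-enoic acid) | C/C=C(/C)C(=O)O | starting material
19 | (Z)-2-methylbut-2-enoic 2,4,6-trichlorobenzoic anhydride | C/C=C(/C)C(=O)OC(=O)c1c(Cl)cc(Cl)cc1Cl | intermediate (not isolated)
20 | (4R,5R,6S)-3-[benzyl(dimethyl)silyl]-2-[(tert-butyldimethylsilyloxy)methyl]-6-[(E)-4-(tert-butyldimethylsilyloxy)-2-methylbut-2-enoyloxy]-4-[(Z)-2-methylbut-2-enoyloxy]-5-(propan-2-yl)cyclohex-2-en-1-one | C/C=C(/C)C(=O)O[C@H]1C([Si](C)(C)Cc2ccccc2)=C(CO[Si](C)(C)C(C)(C)C)C(=O)[C@@H](OC(=O)/C(C)=C/CO[Si](C)(C)C(C)(C)C)[C@H]1C(C)C | intermediate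
21 | (4R,5R,6S)-3-[benzyl(dimethyl)silyl]-6-[(E)-4-hydroxy-2-methylbut-2-enoyloxy]-2-(hydroxymethyl)-4-[(Z)-2-methylbut-2-enoyloxy]-5-(propan-2-yl)cyclohex-2-en-1-one | C/C=C(/C)C(=O)O[C@H]1C([Si](C)(C)Cc2ccccc2)=C(CO)C(=O)[C@@H](OC(=O)/C(C)=C/CO)[C@H]1C(C)C | intermediate (not isolated)
22 | (4R,5R,6S)-3-[fluoro(dimethyl)silyl]-6-[(E)-4-hydroxy-2-methylbut-2-enoyloxy]-2-(hydroxymethyl)-4-[(Z)-2-methylbut-2-enoyloxy]-5-(propan-2-yl)cyclohex-2-en-1-one | C/C=C(/C)C(=O)O[C@H]1C([Si](C)(C)F)=C(CO)C(=O)[C@@H](OC(=O)/C(C)=C/CO)[C@H]1C(C)C | intermediate (not isolated)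
23 | (4S,5S,6S)-6-[(E)-4-hydroxy-2-methylbut-2-enoyloxy]-2-(hydroxymethyl)-4-[(Z)-2-methylbut-2-enoyloxy]-5-(propan-2-yl)cyclohex-2-en-1-one (CNP0281432.2) | C/C=C(/C)C(=O)O[C@H]1C=C(CO)C(=O)[C@@H](OC(=O)/C(C)=C/CO)[C@H]1C(C)C | target

**Step count and risks**

Total steps: 13. Longest linear sequence: 10 steps (steps 1, 2, 3, 4, 5, 7, 8, 11, 12, 13).

Steps most likely to fail:

1. Step 7. The chiral nickel catalyst may discriminate poorly between the two enantiotopic C(=O)–C(α) bonds, giving low enantiomeric purity, or oxidative cyclization at the doubly α-substituted carbonyl may be slow enough for β-hydride elimination to compete. Fallback: starting from 7 and 9, the known achiral insertion (Ni(cod)2 with PCy3, toluene, 60–90 °C) should give 10 together with its mirror image, (4S,5S,6R)-4,6-bis(benzyloxy)-3-[benzyl(dimethyl)silyl]-2-[(tert-butyldimethylsilyloxy)methyl]-5-(propan-2-yl)cyclohex-2-en-1-one F1. The enantiomers would be separated by preparative HPLC on a chiral stationary phase, and the route resumes at 10.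

2. Step 12. Acylation of the silyl-screened, isopropyl-flanked C4 hydroxyl may be too slow, and prolonged heating with amine invites acyl migration from O6 to O4, epimerization at C6 or Z-to-E isomerization of the angelate. Fallback: starting from 17, silicon is taken off first, so that the hydroxyl is no longer screened. TBAF buffered with AcOH in THF should remove both silyl ethers and the ring silyl group to give (4S,5S,6S)-4-hydroxy-6-[(E)-4-hydroxy-2-methylbut-2-enoyloxy]-2-(hydroxymethyl)-5-(propan-2-yl)cyclohex-2-en-1-one F2. TBSCl (2.1 equiv) with imidazole at 0 °C should silylate only the two primary alcohols to give (4S,5S,6S)-2-[(tert-butyldimethylsilyloxy)methyl]-6-[(E)-4-(tert-butyldimethylsilyloxy)-2-methylbut-2-enoyloxy]-4-hydroxy-5-(propan-2-yl)cyclohex-2-en-1-one F3. Acylation of the now unhindered C4 hydroxyl with mixed anhydride 19 should give (4S,5S,6S)-2-[(tert-butyldimethylsilyloxy)methyl]-6-[(E)-4-(tert-butyldimethylsilyloxy)-2-methylbut-2-enoyloxy]-4-[(Z)-2-methylbut-2-enoyloxy]-5-(propan-2-yl)cyclohex-2-en-1-one F4. HF·pyridine in THF/pyridine at 0 °C then gives 23, where this fallback rejoins the route.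

3. Step 11. Discrimination between the C6 and C4 hydroxyls may be insufficient, giving diester or the C4 ester. Fallback: starting from 10, the two oxygens are unveiled one after the other instead of being distinguished by acylation. One equivalent of BCl3 with C6HMe5 at −78 °C should cleave only the C6 benzyl ether, because boron is held between the C1 carbonyl and the C6 ether oxygen while the C4 ether is screened by silicon. This gives (4R,5R,6S)-4-(benzyloxy)-3-[benzyl(dimethyl)silyl]-2-[(tert-butyldimethylsilyloxy)methyl]-6-hydroxy-5-(propan-2-yl)cyclohex-2-en-1-one F5. Yamaguchi esterification with 15 should give (4R,5R,6S)-4-(benzyloxy)-3-[benzyl(dimethyl)silyl]-2-[(tert-butyldimethylsilyloxy)methyl]-6-[(E)-4-(tert-butyldimethylsilyloxy)-2-methylbut-2-enoyloxy]-5-(propan-2-yl)cyclohex-2-en-1-one F6. Excess BCl3 with C6HMe5 at −78 °C then removes the remaining benzyl ether and returns to the route at 17.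

**Further compounds**

F1 | step 7 | (4S,5S,6R)-4,6-bis(benzyloxy)-3-[benzyl(dimethyl)silyl]-2-[(tert-butyldimethylsilyloxy)methyl]-5-(propan-2-yl)cyclohex-2-en-1-one (enantiomer of 10) | C(c2ccccc2)O[C@@H]1C([Si](C)(C)Cc2ccccc2)=C(CO[Si](C)(C)C(C)(C)C)C(=O)[C@H](OCc2ccccc2)[C@@H]1C(C)C
F2 | step 12 | (4S,5S,6S)-4-hydroxy-6-[(E)-4-hydroxy-2-methylbut-2-enoyloxy]-2-(hydroxymethyl)-5-(propan-2-yl)cyclohex-2-en-1-one | O[C@H]1C=C(CO)C(=O)[C@@H](OC(=O)/C(C)=C/CO)[C@H]1C(C)C
F3 | step 12 | (4S,5S,6S)-2-[(tert-butyldimethylsilyloxy)methyl]-6-[(E)-4-(tert-butyldimethylsilyloxy)-2-methylbut-2-enoyloxy]-4-hydroxy-5-(propan-2-yl)cyclohex-2-en-1-one | O[C@H]1C=C(CO[Si](C)(C)C(C)(C)C)C(=O)[C@@H](OC(=O)/C(C)=C/CO[Si](C)(C)C(C)(C)C)[C@H]1C(C)C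
F4 | step 12 | (4S,5S,6S)-2-[(tert-butyldimethylsilyloxy)methyl]-6-[(E)-4-(tert-butyldimethylsilyloxy)-2-methylbut-2-enoyloxy]-4-[(Z)-2-methylbut-2-enoyloxy]-5-(propan-2-yl)cyclohex-2-en-1-one | C/C=C(/C)C(=O)O[C@H]1C=C(CO[Si](C)(C)C(C)(C)C)C(=O)[C@@H](OC(=O)/C(C)=C/CO[Si](C)(C)C(C)(C)C)[C@H]1C(C)C
F5 | step 11 | (4R,5R,6S)-4-(benzyloxy)-3-[benzyl(dimethyl)silyl]-2-[(tert-butyldimethylsilyloxy)methyl]-6-hydroxy-5-(propan-2-yl)cyclohex-2-en-1-one | C(c2ccccc2)O[C@H]1C([Si](C)(C)Cc2ccccc2)=C(CO[Si](C)(C)C(C)(C)C)C(=O)[C@@H](O)[C@H]1C(C)C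
F6 | step 11 | (4R,5R,6S)-4-(benzyloxy)-3-[benzyl(dimethyl)silyl]-2-[(tert-butyldimethylsilyloxy)methyl]-6-[(E)-4-(tert-butyldimethylsilyloxy)-2-methylbut-2-enoyloxy]-5-(propan-2-yl)cyclohex-2-en-1-one | C(c2ccccc2)O[C@H]1C([Si](C)(C)Cc2ccccc2)=C(CO[Si](C)(C)C(C)(C)C)C(=O)[C@@H](OC(=O)/C(C)=C/CO[Si](C)(C)C(C)(C)C)[C@H]1C(C)C
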